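Compound numbers are fixed by the nine steps below and are used in every section. Positions follow depsidone numbering: ring A (the formyl-bearing arene) is C1–C4, C4a, C11a; ring B (the hexasubstituted arene) is C5a, C6–C9, C9a; O5 is the ether oxygen and O10–C11(=O) the ester.

## The problem

Target 17 is a depsidone: ring A and ring B are joined twice, by O5 and by the ester O10–C11, into a seven-membered dioxepinone, and a 2,2-dimethyl-2,3-dihydropyran-4-one is fused to ring B across C7 (ring oxygen) and C8 (ketone carbon). There is no stereocentre, so the difficulty is purely regiochemical. Ring A carries five different substituents (1-methyl, 3-hydroxy, 4-formyl, O5 at C4a, C11 at C11a). Ring B has no hydrogen left: four contiguous oxygens (C9a, C5a, C6, C7) are followed by the acyl carbon at C8 and a methyl group at C9. A lactone closed by plain esterification cannot tell the C9a oxygen from the C6 oxygen, since both flank the ether carbon C5a and both give a seven-membered ring. The aryl ester is opened or transposed by base and nucleophiles, the chromanone can undergo retro-oxa-Michael opening in base, and the aldehyde and electron-rich phenols are sensitive, so late steps must be acidic or neutral. The enabling feature is that ring B, stripped of O10 and the pyranone carbons, is 5-methylpyrogallol arylated on a terminal oxygen. Its two free hydroxyls (at C6 and C7) form a catechol whose ortho-quinone has C9a as the β-carbon of the enone O=C6–C5a=C9a, and the ring A carboxylate lies exactly one seven-membered ring away from that carbon. The C9a–O10 bond can therefore be made from a C–H bond by oxidation, and the symmetry of 5-methylpyrogallol removes any regiochemical question in the arylation.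

## Retrosynthesis

17 ⇒ 16. Only the O–CH3 bond at C3 is cut. The ring A phenol is carried as its methyl ether from the first step because it survives alkyllithiums, carbonate, the anode and strong acid. It lies ortho to the formyl group, so BCl3 can remove it by chelation at the end. A free phenol earlier would put a phenoxide into the SNAr step and a second phenol into the Friedel–Crafts step.

16 ⇒ 13 + 14. The pyranone is cut at C8–C(=O) and at O(C7)–CMe2, giving depsidone catechol 13 and 3-methylbut-2-enoic acid 14. The pyranone cannot be installed earlier, because a pyran oxygen at C7 would destroy the catechol that the key step needs. C8 is the only unsubstituted ring B carbon and C7–OH is the only hydroxyl that can reach the enone, so no regiochemistry has to be controlled. The forward reaction must acylate a pentasubstituted arene in strong acid without opening the lactone.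

13 ⇒ 11 (through ortho-quinone 12). The aryl C9a–O10 bond is cut. Cutting the acyl C11–O10 bond instead would require a tetra-oxygenated ring B with two hydroxyls ortho to the ether carbon that must be distinguished. Cutting the ether bond would require an equally differentiated partner for an intramolecular substitution. The chosen cut removes one oxygen from ring B and leaves acid 11, whose ring B is simply an aryl ether of 5-methylpyrogallol. The forward reaction must oxidise the catechol alone and make the carboxylate add at C9a in a 7-endo conjugate addition.

11 ⇒ 10 ⇒ 9 + 2. Acid 11 is unmasked from tert-butyl ester and acetonide 10 in one acid treatment. The tert-butyl ester is chosen because the carboxyl group sits between two ortho substituents, where saponification of a methyl ester would be unreliable, whereas acidolysis by alkyl–oxygen cleavage is not hindered. The ether bond C4a–O5 of 10 is cut by SNAr logic to fluoro aldehyde ester 9, whose fluoride lies between formyl and ester, and phenol 2, which has a single free hydroxyl.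

2 ⇒ 1. The acetonide is cut to 5-methylpyrogallol 1. Because 1 is symmetric, either pair of adjacent hydroxyls gives the same ketal.

9 ⇒ 6 ⇒ 5 ⇒ 3. Both carbonyl carbons of ring A are cut back to C–H bonds of 3-fluoro-5-methylanisole 3 by two directed metalations. The order is fixed by acidity: the hydrogen between fluorine and methoxy goes first and becomes the formyl carbon (5), which is masked as dimethyl acetal 6. The remaining hydrogen ortho to fluorine goes second and becomes the ester carbon.

## Roads not taken

Alternative 1: Ring B is built from a four-membered ring. The cut is the C9–C9a bond. Heating cyclobutenone A1 opens it to a dienylketene, six-electron ring closure and enolisation follow, and hydroquinone diaryl ether A2 results, with the ketene carbon as the phenol carbon C9a. Its merit is real: all four ring B oxygens are placed and differentiated by construction (C9a–OH and C7–OH free, C6 as methyl ether, C5a as the diaryl ether). The lactone then closes by ordinary esterification onto the only hydroxyl ortho to the ether carbon. In this respect it is safer than the chosen plan, whose key step stretches a known reaction to a new ring size. Its weak points are several: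
- A1 must be assembled on a four-membered ring carrying two different oxygen substituents, one of them the hindered aryloxy group of ring A, and the propenyl nucleophile must add to the right one of two carbonyl groups.
- Ring A travels as an acetal and a doubly ortho-substituted methyl ester that is hard to saponify.
- A ring B methyl ether must later be removed beside the ring A one.
- The pyranone is still missing.

The chosen plan sets against this a ring B that is bought complete as 1, the conversion of a single C–H into C–O, and a clearly shorter sequence.

Alternative 2: The pyran ring is cut at the benzylic carbon–CH2 bond and the O–CMe2 bond. Salicylaldehyde A3 with HC(OMe)3 and catalytic TfOH gives a methoxy-substituted ortho-quinone methide, which adds 2-methylpropene A4 to give chroman A5, whose methoxy-bearing carbon is the latent ketone. It is better than step 8 of the chosen plan in one respect: the pyran ring is made on a simple arene under catalytic acid, so no hot strong acid ever meets the lactone. Its weak points: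
- The key step is spent on the easiest ring.
- A5 still lacks the oxygen at the future C9a.
- Its two aryl methyl ethers must be told apart, one becoming O5 and one the free hydroxyl.
- The benzylic ether needs two further steps to become the ketone.
- A4 is a gaseous and only moderately nucleophilic partner for a quinone methide.
- The seven-membered ring remains entirely unsolved.

The chosen plan answers with a one-step annulation on 13 that has no regiochemical choice, and with a fallback for it.

Alternative 3: The ether bond C4a–O5 is cut with ring A not yet aromatic. TsOH-catalysed dehydration of keto ester A6 lets the free ring B phenol add to the ring A ketone β to the ester carbonyl, giving β-aryloxy enoate A7 and closing the seven-membered ring. Its advantage is that the closure is a condensation under thermodynamic control, with no activated fluoride and no redox step. That makes it better precedented than the anodic closure. Its weak points: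
- A6 is an aryl ester of a cyclic diketo acid, prone to decarboxylation and acyl transfer.
- Making A6 requires mono-acylation of one hydroxyl of an unsymmetrical catechol, which is the very ambiguity the target poses.
- Ring A must afterwards be dehydrogenated and then formylated at C4 in competition with C2 and with the electron-rich ring B.
- Two ring B methyl ethers must be differentiated.
- The pyranone is still to be built.

The chosen plan sets against this an aromatic ring A whose formyl group is placed by directed metalation at the start, and fewer steps.

Key step: step 7

Assumption: 5-methylpyrogallol 1 and 3-fluoro-5-methylanisole 3 are taken as purchasable; should 1 be unavailable, it is one BBr3 demethylation away from 3,4,5-trimethoxytoluene.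

## Route

Step 1
Reactants: 1 5-methylpyrogallol (5-methylbenzene-1,2,3-triol)
Product: 2 2,2,6-trimethyl-1,3-benzodioxol-4-ol
Conditions: 2,2-dimethoxypropane, TsOH·H2O (cat.), toluene, reflux, MeOH distilled off
Reagents that add atoms: 2,2-dimethoxypropane, COC(C)(C)OC
Why: Acid-catalysed transketalisation of an ortho-dihydroxy pair is standard for pyrogallols; only one five-membered ketal can form, and because 1 is symmetric both possible ketals are the same compound, leaving one hydroxyl free.

Step 2
Reactants: 3 3-fluoro-5-methylanisole (1-fluoro-3-methoxy-5-methylbenzene)
Product: 5 2-fluoro-6-methoxy-4-methylbenzaldehyde, via aryllithium 4 (not isolated)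
Conditions: n-BuLi, THF, −78 °C; DMF, −78 to 0 °C; aq. NH4Cl
Reagents that add atoms: N,N-dimethylformamide, CN(C)C=O
Why: Directed ortho-metalation: the hydrogen between fluorine and methoxy is acidified by both groups and is removed selectively at −78 °C, where loss of LiF to an aryne does not occur; formylation of 4 with DMF gives the aldehyde on work-up.

Step 3
Reactants: 5 2-fluoro-6-methoxy-4-methylbenzaldehyde
Product: 6 2-(dimethoxymethyl)-1-fluoro-3-methoxy-5-methylbenzene
Conditions: HC(OMe)3, TsOH·H2O (cat.), MeOH, rt; Et3N quench
Reagents that add atoms: trimethyl orthoformate, COC(OC)OC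
Why: Acid-catalysed acetalisation with the orthoester as methoxy donor and water scavenger; the dimethyl acetal shields the aldehyde from the alkyllithium of step 4 and is removed again by dilute acid.

Step 4
Reactants: 6 2-(dimethoxymethyl)-1-fluoro-3-methoxy-5-methylbenzene
Product: 9 tert-butyl 2-fluoro-3-formyl-4-methoxy-6-methylbenzoate, via aryllithium 7 (not isolated), via acetal ester 8 (not isolated)
Conditions: s-BuLi, PMDTA, THF, −78 °C; Boc2O, −78 °C; then 1 M aq. HCl–THF, rt
Reagents that add atoms: di-tert-butyl dicarbonate, CC(C)(C)OC(=O)OC(=O)OC(C)(C)C; water, O
Why: Directed ortho-metalation under amine-complexed, acidity-controlled conditions removes the one hydrogen ortho to fluorine in preference to the one ortho to methoxy, whose lone pairs point toward the acetal and coordinate lithium poorly; acylation of 7 with Boc2O gives tert-butyl ester 8 directly, and the dilute-acid work-up hydrolyses the dimethyl acetal while the tert-butyl ester survives.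

Step 5
Reactants: 9 tert-butyl 2-fluoro-3-formyl-4-methoxy-6-methylbenzoate; 2 2,2,6-trimethyl-1,3-benzodioxol-4-ol
Product: 10 tert-butyl 3-formyl-4-methoxy-6-methyl-2-[(2,2,6-trimethyl-1,3-benzodioxol-4-yl)oxy]benzoate
Conditions: K2CO3, DMF, 70 °C, Ar
Reagents that add atoms: none
Why: Nucleophilic aromatic substitution by addition–elimination: the fluoride is activated by a coplanar ortho formyl group and an ortho ester and is displaced by the phenoxide of 2; the other two ring B oxygens are locked in the ketal, so only one ether can form.

Step 6
Reactants: 10 tert-butyl 3-formyl-4-methoxy-6-methyl-2-[(2,2,6-trimethyl-1,3-benzodioxol-4-yl)oxy]benzoate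
Product: 11 2-(2,3-dihydroxy-5-methylphenoxy)-3-formyl-4-methoxy-6-methylbenzoic acid
Conditions: TFA–H2O (9:1), 0 °C to rt, Ar
Reagents that add atoms: none
Why: Acidolysis: the tert-butyl ester cleaves by alkyl–oxygen fission (tert-butyl cation lost as 2-methylpropene), which the two ortho substituents do not hinder, and aqueous TFA hydrolyses the aryl ketal; the aldehyde, the diaryl ether and the methyl ether are inert to these conditions.

Step 7
Reactants: 11 2-(2,3-dihydroxy-5-methylphenoxy)-3-formyl-4-methoxy-6-methylbenzoic acid
Product: 13 6,7-dihydroxy-3-methoxy-1,9-dimethyl-11-oxo-11H-dibenzo[b,e][1,4]dioxepine-4-carbaldehyde, via ortho-quinone 12 (not isolated)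
Conditions: divided cell, graphite-felt anode, Pt cathode, controlled potential just past the first anodic wave of 11, MeCN–aq. NaH2PO4/Na2HPO4 buffer pH 6 (1:1), 5 mM, rt, Ar, 2 F/mol
Reagents that add atoms: none
Why: The catechol of 11 is by far its most easily oxidised group and gives up two electrons and two protons to form ortho-quinone 12, while the electron-poor ring A, the aldehyde and the carboxylate are untouched at this potential. The ring A carboxylate then adds in conjugate fashion to C9a, the β-carbon of the enone O=C6–C5a=C9a, and enolisation of the adduct restores the aromatic catechol as lactone 13 (electron transfer followed by a chemical step). The closest known reaction type is the anodic oxidation of catechols in buffered aqueous media with Michael addition of a nucleophile to the quinone, including capture by a tethered carboxylate to give five- and six-membered aryl lactones; the present case extends the ring size only. The ring closes in the 7-endo-trig mode, and this is eased because the ring atoms other than the two oxygens belong to two arenes and a carboxyl group, so that only the two ether torsions and the aryl–carboxylate torsion have to be fixed. No stereocentre is formed. The site selectivity required is addition at C9a and not at the methyl-bearing β-carbon C9 or at the carbonyl carbon C6 or the ether-bearing C5a; the tether secures it because C9 is out of reach, and additions at C6 or C5a are reversible and cannot rearomatise, whereas addition at C9a is made irreversible by enolisation. The ether oxygen is a weak donor toward ring B because its lone pair is drawn into the formyl- and carboxyl-substituted ring A, so C9a stays electrophilic. Over-oxidation is limited because the new acyloxy group makes catechol 13 harder to oxidise than 11, and high dilution with slow generation of 12 at a fixed potential disfavours attack of 11 or water on the quinone.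

Step 8
Reactants: 13 6,7-dihydroxy-3-methoxy-1,9-dimethyl-11-oxo-11H-dibenzo[b,e][1,4]dioxepine-4-carbaldehyde; 14 3-methylbut-2-enoic acid
Product: 16 3-O-methyl ether of target 17 (depsidone 13 with a 2,2-dimethyl-2,3-dihydropyran-4-one fused at C7–O and C8–C=O), via aryl enone 15 (not isolated)
Conditions: P2O5–MeSO3H (1:10 w/w), 60 °C
Reagents that add atoms: none
Why: Tandem Friedel–Crafts acylation and oxa-Michael addition, the standard one-pot chromanone synthesis from phenols and 3-methylbut-2-enoic acid: C8 is the only unsubstituted ring B carbon, ortho to the C7 hydroxyl and para to O5, while ring A is deactivated by two carbonyl groups; enone 15 closes 6-endo-trig through C7–OH, the only hydroxyl that can reach its β-carbon.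

Step 9
Reactants: 16 3-O-methyl ether of target 17
Product: 17 target depsidone CNP0271978.0 (3,6-dihydroxy-4-formyl-1,9-dimethyl depsidone with a 2,2-dimethyl-2,3-dihydropyran-4-one fused at C7–O and C8–C=O)
Conditions: BCl3, CH2Cl2, −78 to 0 °C; then H2O
Reagents that add atoms: none
Why: Chelation-assisted Lewis-acid ether cleavage: BCl3 bridges the formyl oxygen and the ortho methoxy oxygen and chloride removes the methyl group; 16 has no other methyl ether, and the lactone, the chromanone and the ring B phenol are recovered on aqueous work-up.

## Compound list

1 | 5-methylpyrogallol (5-methylbenzene-1,2,3-triol) | Cc1cc(O)c(O)c(O)c1 | starting material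
2 | 2,2,6-trimethyl-1,3-benzodioxol-4-ol | Cc1cc(O)c2OC(C)(C)Oc2c1 | intermediate
3 | 3-fluoro-5-methylanisole | COc1cc(C)cc(F)c1 | starting material
4 | (2-fluoro-6-methoxy-4-methylphenyl)lithium | [Li]c1c(F)cc(C)cc1OC | intermediate
5 | 2-fluoro-6-methoxy-4-methylbenzaldehyde | COc1cc(C)cc(F)c1C=O | intermediate
6 | 2-(dimethoxymethyl)-1-fluoro-3-methoxy-5-methylbenzene | COc1cc(C)cc(F)c1C(OC)OC | intermediate
7 | [3-(dimethoxymethyl)-2-fluoro-4-methoxy-6-methylphenyl]lithium | [Li]c1c(C)cc(OC)c(C(OC)OC)c1F | intermediate
8 | tert-butyl 3-(dimethoxymethyl)-2-fluoro-4-methoxy-6-methylbenzoate | Cc1cc(OC)c(C(OC)OC)c(F)c1C(=O)OC(C)(C)C | intermediate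
9 | tert-butyl 2-fluoro-3-formyl-4-methoxy-6-methylbenzoate | Cc1cc(OC)c(C=O)c(F)c1C(=O)OC(C)(C)C | intermediate
10 | tert-butyl 3-formyl-4-methoxy-6-methyl-2-[(2,2,6-trimethyl-1,3-benzodioxol-4-yl)oxy]benzoate | Cc1cc(OC)c(C=O)c(Oc2cc(C)cc3OC(C)(C)Oc23)c1C(=O)OC(C)(C)C | intermediate
11 | 2-(2,3-dihydroxy-5-methylphenoxy)-3-formyl-4-methoxy-6-methylbenzoic acid | Cc1cc(OC)c(C=O)c(Oc2cc(C)cc(O)c2O)c1C(=O)O | intermediate
12 | 3-formyl-4-methoxy-6-methyl-2-[(3-methyl-5,6-dioxocyclohexa-1,3-dien-1-yl)oxy]benzoic acid | Cc1cc(OC)c(C=O)c(OC2=CC(C)=CC(=O)C2=O)c1C(=O)O | intermediate
13 | 6,7-dihydroxy-3-methoxy-1,9-dimethyl-11-oxo-11H-dibenzo[b,e][1,4]dioxepine-4-carbaldehyde | Cc1cc(OC)c(C=O)c2c1C(=O)Oc1c(C)cc(O)c(O)c1O2 | intermediate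
14 | 3-methylbut-2-enoic acid | CC(C)=CC(=O)O | starting material
15 | 6,7-dihydroxy-3-methoxy-1,9-dimethyl-8-(3-methylbut-2-enoyl)-11-oxo-11H-dibenzo[b,e][1,4]dioxepine-4-carbaldehyde | Cc1cc(OC)c(C=O)c2c1C(=O)Oc1c(C)c(C(=O)C=C(C)C)c(O)c(O)c1O2 | intermediate
16 | 3-O-methyl ether of 17 (6-hydroxy-3-methoxy-4-formyl-1,9-dimethyl depsidone with a 2,2-dimethyl-2,3-dihydropyran-4-one fused at C7–O and C8–C=O) | Cc1cc(OC)c(C=O)c2c1C(=O)Oc1c(C)c3c(c(O)c1O2)OC(C)(C)CC3=O | intermediate
17 | CNP0271978.0 (3,6-dihydroxy-4-formyl-1,9-dimethyl depsidone with a 2,2-dimethyl-2,3-dihydropyran-4-one fused at C7–O and C8–C=O; no stereocentre) | Cc1cc(O)c(C=O)c2c1C(=O)Oc1c(C)c3c(c(O)c1O2)OC(C)(C)CC3=O | target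

## Step count and risks

Total: 9 steps. Longest linear sequence: 8 steps (3 → 17 through steps 2–9); step 1 is the one-step side branch.

Step 7 (key step). The likely failure is that quinone 12 is consumed by bimolecular processes before the seven-membered conjugate addition takes place: attack by water or by unoxidised 11, or filming of the electrode. A second possibility is reversible addition of the carboxylate at the ether-bearing carbon, followed by loss of the ring A oxygen and transposition of ester and ether. The fallback sets out from 2 and 9 and returns at 13. It places the lactone oxygen on ring B before the rings are joined and closes the lactone by esterification.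
- Magnesium-mediated ortho-formylation of 2 (MgCl2, Et3N, paraformaldehyde, MeCN, reflux) at its only free ortho carbon gives 4-hydroxy-2,2,6-trimethyl-1,3-benzodioxole-5-carbaldehyde F1.
- Dakin oxidation (H2O2, aq. NaOH) gives 2,2,6-trimethyl-1,3-benzodioxole-4,5-diol F2.
- SNAr on 9 with one equivalent of K2CO3, through the more acidic 4-hydroxyl beside the ring oxygen, gives tert-butyl 3-formyl-2-[(5-hydroxy-2,2,6-trimethyl-1,3-benzodioxol-4-yl)oxy]-4-methoxy-6-methylbenzoate F3.
- Anhydrous TsOH in warm toluene removes the tert-butyl group without touching the ketal, giving 3-formyl-2-[(5-hydroxy-2,2,6-trimethyl-1,3-benzodioxol-4-yl)oxy]-4-methoxy-6-methylbenzoic acid F4.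
- Carbodiimide lactonisation (EDC·HCl, DMAP, CH2Cl2) onto the only free hydroxyl gives the 6,7-O-isopropylidene ketal of 13, F5.
- TFA–H2O then frees 13.

The price is four more steps and a regiochemical question in the arylation of F2 that the oxidative route does not have.

Step 8. The hot, strongly acidic medium may ionise the doubly ortho-substituted aryl ester to an acylium ion and open the lactone, may condense the aldehyde with an electron-rich ring of a second molecule, or may stop at O-acylation. The fallback sets out from 13 and returns at 15 and then 16 under neutral conditions. Mono-acylation of the less hindered C7 hydroxyl with 3-methylbut-2-enoyl chloride (Et3N, CH2Cl2, −20 °C) gives the 7-O-(3-methylbut-2-enoyl) ester of 13, F6. Photo-Fries rearrangement (254 nm, MeCN) moves the acyl group to the only free ortho carbon to give 15, which closes to 16 on brief contact with NaOAc in MeOH.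

Step 4. Regiocontrol of the deprotonation may be lost, through competing metalation beside the methoxy group or at the benzylic methyl group, and warming may cause loss of LiF to an aryne. The fallback sets out from 5 and returns at 7 by fixing the site with bromine. Bromination of 5 para to the methoxy group (NBS, MeCN, rt) gives 3-bromo-2-fluoro-6-methoxy-4-methylbenzaldehyde F7. Acetalisation as in step 3 gives 2-bromo-4-(dimethoxymethyl)-3-fluoro-5-methoxy-1-methylbenzene F8. Bromine–lithium exchange (n-BuLi, THF, −78 °C) generates 7 regiospecifically, and 7 is carried on to 8 and 9 as in step 4.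

Step 6. The tert-butyl cation may alkylate the electron-rich catechol ring, and the freed catechol may air-oxidise during isolation. The fallback sets out from 6 and returns at 11 without generating a carbocation.
- Aryllithium 7 is trapped with allyl chloroformate and worked up with dilute HCl as in step 4 to give allyl 2-fluoro-3-formyl-4-methoxy-6-methylbenzoate F9.
- SNAr with 2 as in step 5 gives allyl 3-formyl-4-methoxy-6-methyl-2-[(2,2,6-trimethyl-1,3-benzodioxol-4-yl)oxy]benzoate F10.
- Deallylation with Pd(PPh3)4 and morpholine (THF, rt) gives 3-formyl-4-methoxy-6-methyl-2-[(2,2,6-trimethyl-1,3-benzodioxol-4-yl)oxy]benzoic acid F11.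
- TFA–H2O then hydrolyses only the ketal, giving 11.

## Further compounds

F1 | step 7 | 4-hydroxy-2,2,6-trimethyl-1,3-benzodioxole-5-carbaldehyde | Cc1cc2OC(C)(C)Oc2c(O)c1C=O
F2 | step 7 | 2,2,6-trimethyl-1,3-benzodioxole-4,5-diol | Cc1cc2OC(C)(C)Oc2c(O)c1O
F3 | step 7 | tert-butyl 3-formyl-2-[(5-hydroxy-2,2,6-trimethyl-1,3-benzodioxol-4-yl)oxy]-4-methoxy-6-methylbenzoate | Cc1cc(OC)c(C=O)c(Oc2c(O)c(C)cc3OC(C)(C)Oc23)c1C(=O)OC(C)(C)C
F4 | step 7 | 3-formyl-2-[(5-hydroxy-2,2,6-trimethyl-1,3-benzodioxol-4-yl)oxy]-4-methoxy-6-methylbenzoic acid | Cc1cc(OC)c(C=O)c(Oc2c(O)c(C)cc3OC(C)(C)Oc23)c1C(=O)O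
F5 | step 7 | 6,7-O-isopropylidene ketal of 13 | Cc1cc(OC)c(C=O)c2c1C(=O)Oc1c(C)cc3OC(C)(C)Oc3c1O2
F6 | step 8 | 7-O-(3-methylbut-2-enoyl) ester of 13 | Cc1cc(OC)c(C=O)c2c1C(=O)Oc1c(C)cc(OC(=O)C=C(C)C)c(O)c1O2
F7 | step 4 | 3-bromo-2-fluoro-6-methoxy-4-methylbenzaldehyde | COc1cc(C)c(Br)c(F)c1C=O
F8 | step 4 | 2-bromo-4-(dimethoxymethyl)-3-fluoro-5-methoxy-1-methylbenzene | COc1cc(C)c(Br)c(F)c1C(OC)OC
F9 | step 6 | allyl 2-fluoro-3-formyl-4-methoxy-6-methylbenzoate | Cc1cc(OC)c(C=O)c(F)c1C(=O)OCC=C
F10 | step 6 | allyl 3-formyl-4-methoxy-6-methyl-2-[(2,2,6-trimethyl-1,3-benzodioxol-4-yl)oxy]benzoate | Cc1cc(OC)c(C=O)c(Oc2cc(C)cc3OC(C)(C)Oc23)c1C(=O)OCC=C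
F11 | step 6 | 3-formyl-4-methoxy-6-methyl-2-[(2,2,6-trimethyl-1,3-benzodioxol-4-yl)oxy]benzoic acid | Cc1cc(OC)c(C=O)c(Oc2cc(C)cc3OC(C)(C)Oc23)c1C(=O)O
A1 | alternative 1 | methyl 3-(1,3-dioxolan-2-yl)-2-{[3-hydroxy-2-methoxy-4-oxo-3-[(E)-prop-1-enyl]cyclobut-1-en-1-yl]oxy}-4-methoxy-6-methylbenzoate (racemic) | COC(=O)c1c(C)cc(OC)c(C2OCCO2)c1OC1=C(OC)C(O)(/C=C/C)C1=O
A2 | alternative 1 | methyl 2-(2,5-dihydroxy-6-methoxy-3-methylphenoxy)-3-(1,3-dioxolan-2-yl)-4-methoxy-6-methylbenzoate | COC(=O)c1c(C)cc(OC)c(C2OCCO2)c1Oc1c(O)c(C)cc(O)c1OC
A3 | alternative 2 | 2-hydroxy-3,4-dimethoxy-6-methylbenzaldehyde | Cc1cc(OC)c(OC)c(O)c1C=O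
A4 | alternative 2 | 2-methylpropene | CC(C)=C
A5 | alternative 2 | 4,7,8-trimethoxy-2,2,5-trimethylchroman (racemic) | COC1CC(C)(C)Oc2c(OC)c(OC)cc(C)c21
A6 | alternative 3 | (2-hydroxy-3,4-dimethoxy-6-methylphenyl) 2-methyl-4,6-dioxocyclohexane-1-carboxylate (racemic) | CC1CC(=O)CC(=O)C1C(=O)Oc1c(C)cc(OC)c(OC)c1O
A7 | alternative 3 | 6,7-dimethoxy-1,9-dimethyl-1,2-dihydrodibenzo[b,e][1,4]dioxepine-3,11(4H)-dione (racemic) | CC1CC(=O)CC2=C1C(=O)Oc1c(C)cc(OC)c(OC)c1O2
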